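The dihydrofuran ring is disconnected at O1–C2, leading back to a triarylethylene in which the C2=C3 alkene carries the 4-hydroxyphenyl ring B on C2, and ring A (5-bromo-2-hydroxyphenyl) plus the bis-silylated resorcinol ring C on C3. Because the para-hydroxyl of ring B is conjugated with C3 through C2, the alkene behaves as an extended enol. A chiral phosphoric acid can therefore deliver a proton to C3, and the ring A hydroxyl then closes onto C2 of the resulting p-quinone methide, forming the ring and both stereocentres at once. The resorcinol oxygens travel as silyl ethers so that nothing harsher than buffered fluoride follows; the C5 bromide later carries the stilbene arm by Heck coupling.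

Key step: step 8

Remarks and assumptions
- Atom numbers (O1, C2, C3, C5) are those of the 2,3-dihydrobenzofuran of the target. Ring A is its benzo ring, ring B the 4-hydroxyphenyl on C2, ring C the resorcinol ring on C3, ring D the resorcinol ring of the styryl arm. TBS = tert-butyldimethylsilyl.
- Which antipode of the phosphoric acid leads to the (2S,3S) series cannot be derived from precedent; the route is written for the one that gives this series, which the first experiment would identify.
- Alkenes 11 and 12 are carried as E/Z mixtures, because both isomers converge on the same quinone methide in step 8.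
- From step 5 to step 7 no acid meets the alkene once the ring A hydroxyl is free, so no racemic ring closure can precede the chiral acid.

Step 1
Reactants: 1 5-bromoresorcinol
Product: 2 1-bromo-3,5-bis[(tert-butyldimethylsilyl)oxy]benzene
Conditions: TBSCl (2.4 equiv), imidazole, DMF, rt
Reagents that add atoms: tert-butyldimethylsilyl chloride, CC(C)(C)[Si](C)(C)Cl
Why: Imidazole-promoted silylation of both phenols; the aryl TBS ethers should survive the organometallic, Lewis acid and palladium steps ahead and leave at the end with fluoride.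

Step 2
Reactants: 2 1-bromo-3,5-bis[(tert-butyldimethylsilyl)oxy]benzene
Product: 3 3,5-bis[(tert-butyldimethylsilyl)oxy]styrene
Conditions: Bu3SnCH=CH2, Pd(PPh3)4 (3 mol%), BHT (cat.), toluene, 100 °C
Reagents that add atoms: tributyl(vinyl)stannane, CCCC[Sn](CCCC)(CCCC)C=C
Why: Migita–Kosugi–Stille vinylation of an aryl bromide under neutral conditions, which should leave the aryl silyl ethers intact.

Step 3
Reactants: 4 5-bromosalicylaldehyde
Product: 5 2-(allyloxy)-5-bromobenzaldehyde
Conditions: allyl bromide, K2CO3, DMF, rt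
Reagents that add atoms: allyl bromide, C=CCBr
Why: Williamson ether synthesis on the phenoxide; the allyl group blocks the ring A hydroxyl until it can be released under neutral conditions that do not touch the silyl ethers.

Step 4
Reactants: 2 1-bromo-3,5-bis[(tert-butyldimethylsilyl)oxy]benzene; 5 2-(allyloxy)-5-bromobenzaldehyde
Product: 7 [2-(allyloxy)-5-bromophenyl]{3,5-bis[(tert-butyldimethylsilyl)oxy]phenyl}methanol (racemic), via arylmagnesium bromide 6 (not isolated)
Conditions: Mg, THF, 50 °C; then 5, 0 °C; aq. NH4Cl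
Reagents that add atoms: none
Why: Grignard formation and 1,2-addition to the aldehyde, which is much faster than any exchange at the aryl bromide of 5; the carbinol centre is racemic and disappears in step 6.

Step 5
Reactants: 7 [2-(allyloxy)-5-bromophenyl]{3,5-bis[(tert-butyldimethylsilyl)oxy]phenyl}methanol
Product: 8 diethyl {[2-(allyloxy)-5-bromophenyl]{3,5-bis[(tert-butyldimethylsilyl)oxy]phenyl}methyl}phosphonate (racemic)
Conditions: P(OEt)3 (3 equiv), ZnBr2 (20 mol%), CH2Cl2, rt
Reagents that add atoms: triethyl phosphite, CCOP(OCC)OCC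
Why: Lewis acid-mediated Michaelis–Arbuzov reaction, in which ZnBr2 ionises the electron-rich benzhydrol to a diarylmethyl cation that the phosphite captures before losing one ethyl group.

Step 6
Reactants: 8 diethyl {[2-(allyloxy)-5-bromophenyl]{3,5-bis[(tert-butyldimethylsilyl)oxy]phenyl}methyl}phosphonate; 9 4-(allyloxy)benzaldehyde
Product: 11 1-(allyloxy)-2-{2-[4-(allyloxy)phenyl]-1-{3,5-bis[(tert-butyldimethylsilyl)oxy]phenyl}ethenyl}-4-bromobenzene (E/Z mixture), via lithiated phosphonate 10 (not isolated)
Conditions: LiN(i-Pr)2 (1.05 equiv), THF, −78 °C; then 9, −78 °C → rt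
Reagents that add atoms: none
Why: Horner–Wadsworth–Emmons olefination of a diarylmethylphosphonate anion with an aromatic aldehyde, an established way to triarylethylenes; the alkene geometry is irrelevant for step 8 and the alkene is formed without acid.

Step 7
Reactants: 11 1-(allyloxy)-2-{2-[4-(allyloxy)phenyl]-1-{3,5-bis[(tert-butyldimethylsilyl)oxy]phenyl}ethenyl}-4-bromobenzene
Product: 12 4-bromo-2-[1-{3,5-bis[(tert-butyldimethylsilyl)oxy]phenyl}-2-(4-hydroxyphenyl)ethenyl]phenol (E/Z mixture)
Conditions: Pd(PPh3)4 (5 mol%), morpholine (10 equiv), THF, rt; pH 7 buffer work-up; Et3N-deactivated silica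
Reagents that add atoms: none
Why: Tsuji–Trost deallylation, in which zerovalent palladium ionises both aryl allyl ethers and morpholine captures the allyl units, under conditions that are not acidic, do not cleave aryl silyl ethers and should not insert into the electron-rich C–Br bond at room temperature.

Step 8
Reactants: 12 4-bromo-2-[1-{3,5-bis[(tert-butyldimethylsilyl)oxy]phenyl}-2-(4-hydroxyphenyl)ethenyl]phenol
Product: 14 4-[(2S,3S)-3-{3,5-bis[(tert-butyldimethylsilyl)oxy]phenyl}-5-bromo-2,3-dihydro-1-benzofuran-2-yl]phenol, via p-quinone methide 13 (not isolated)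
Conditions: 3,3′-bis(2,4,6-triisopropylphenyl)-1,1′-binaphthyl-2,2′-diyl hydrogen phosphate (10 mol%, enantiomer chosen for the (2S,3S) product), toluene (0.02 M), 4 Å MS, −20 °C → rt; then Et3N
Reagents that add atoms: none
Why: Proposed new method: the phosphoric acid should transfer its proton to C3 of 12 (the carbon β to ring B) while its P=O oxygen accepts the 4-OH proton, giving the neutral p-quinone methide 13 hydrogen-bonded to the catalyst, after which the ring A hydroxyl adds to C2 and ring B rearomatises; the closest known reaction types are chiral phosphoric acid-catalysed 1,6-additions to p-quinone methides generated in situ from 4-hydroxystyrenes and achiral acid-mediated hydroalkoxylation of 2-hydroxystilbenes. The dihydrofuran ring closes in a 5-exo-trig mode, since the C2=C bond of the quinone methide that is attacked lies outside the new ring. C3 is under catalyst control: protonation is reversible, the two enantiomers of 13 equilibrate through 12, and closure inside the chiral phosphate, which binds the quinone methide oxygen and the ring A hydroxyl at the same time, should consume one of them faster; C2 is under substrate control, the oxygen attacking the face that places ring B anti to ring C, which is also the more stable trans arrangement. The step needs protonation at C3 and not at C2, and the para-hydroxyl of ring B secures this by making C3 the nucleophilic end of the extended enol, whereas a cation at C3 would rest on the twisted, bromine-deactivated ring A, has no ring-closing outlet and returns to 12. Racemic background closure is held down by keeping 12 free of other acids and of amine, by dilution and by low temperature, and the acid is quenched as soon as 12 is consumed so that 14 is not reopened.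

Step 9
Reactants: 14 4-[(2S,3S)-3-{3,5-bis[(tert-butyldimethylsilyl)oxy]phenyl}-5-bromo-2,3-dihydro-1-benzofuran-2-yl]phenol
Product: 15 (2S,3S)-3-{3,5-bis[(tert-butyldimethylsilyl)oxy]phenyl}-5-bromo-2-{4-[(tert-butyldimethylsilyl)oxy]phenyl}-2,3-dihydro-1-benzofuran
Conditions: TBSCl, imidazole, CH2Cl2, 0 °C → rt
Reagents that add atoms: tert-butyldimethylsilyl chloride, CC(C)(C)[Si](C)(C)Cl
Why: Standard silylation of the ring B phenol, which shuts off base-induced opening of the dihydrofuran through a quinone methide during the Heck step and makes all protecting groups identical.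

Step 10
Reactants: 15 (2S,3S)-3-{3,5-bis[(tert-butyldimethylsilyl)oxy]phenyl}-5-bromo-2-{4-[(tert-butyldimethylsilyl)oxy]phenyl}-2,3-dihydro-1-benzofuran; 3 3,5-bis[(tert-butyldimethylsilyl)oxy]styrene
Product: 16 (2S,3S)-3-{3,5-bis[(tert-butyldimethylsilyl)oxy]phenyl}-5-[(E)-2-{3,5-bis[(tert-butyldimethylsilyl)oxy]phenyl}ethenyl]-2-{4-[(tert-butyldimethylsilyl)oxy]phenyl}-2,3-dihydro-1-benzofuran
Conditions: Pd2(dba)3 (2 mol%), P(t-Bu)3 (8 mol%), Cy2NMe (1.5 equiv), 1,4-dioxane, rt → 50 °C
Reagents that add atoms: none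
Why: Mizoroki–Heck reaction with a P(t-Bu)3-ligated palladium catalyst, which couples electron-rich aryl bromides near room temperature; syn insertion and syn β-hydride elimination should give the E-stilbene, and C2 and C3 are not involved.

Step 11
Reactants: 16 (2S,3S)-3-{3,5-bis[(tert-butyldimethylsilyl)oxy]phenyl}-5-[(E)-2-{3,5-bis[(tert-butyldimethylsilyl)oxy]phenyl}ethenyl]-2-{4-[(tert-butyldimethylsilyl)oxy]phenyl}-2,3-dihydro-1-benzofuran
Product: 17 (2S,3S)-trans-δ-viniferin
Conditions: Bu4NF (6 equiv), AcOH (6 equiv), THF, 0 °C → rt, argon, exclusion of light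
Reagents that add atoms: none
Why: Fluoride-induced cleavage of the five aryl silyl ethers, buffered with acetic acid so that each phenoxide is protonated at once and the acid- and base-sensitive 2-aryl-dihydrobenzofuran is not opened.

Compound list
1 | 5-bromoresorcinol (5-bromobenzene-1,3-diol) | Oc1cc(O)cc(Br)c1 | starting material
2 | 1-bromo-3,5-bis[(tert-butyldimethylsilyl)oxy]benzene | CC(C)(C)[Si](C)(C)Oc1cc(Br)cc(O[Si](C)(C)C(C)(C)C)c1 | intermediate
3 | 3,5-bis[(tert-butyldimethylsilyl)oxy]styrene | C=Cc1cc(O[Si](C)(C)C(C)(C)C)cc(O[Si](C)(C)C(C)(C)C)c1 | intermediate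
4 | 5-bromosalicylaldehyde | O=Cc1cc(Br)ccc1O | starting material
5 | 2-(allyloxy)-5-bromobenzaldehyde | C=CCOc1ccc(Br)cc1C=O | intermediate
6 | {3,5-bis[(tert-butyldimethylsilyl)oxy]phenyl}magnesium bromide (not isolated) | CC(C)(C)[Si](C)(C)Oc1cc([Mg]Br)cc(O[Si](C)(C)C(C)(C)C)c1 | intermediate
7 | [2-(allyloxy)-5-bromophenyl]{3,5-bis[(tert-butyldimethylsilyl)oxy]phenyl}methanol (racemic) | C=CCOc1ccc(Br)cc1C(O)c1cc(O[Si](C)(C)C(C)(C)C)cc(O[Si](C)(C)C(C)(C)C)c1 | intermediate
8 | diethyl {[2-(allyloxy)-5-bromophenyl]{3,5-bis[(tert-butyldimethylsilyl)oxy]phenyl}methyl}phosphonate (racemic) | C=CCOc1ccc(Br)cc1C(c1cc(O[Si](C)(C)C(C)(C)C)cc(O[Si](C)(C)C(C)(C)C)c1)P(=O)(OCC)OCC | intermediate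
9 | 4-(allyloxy)benzaldehyde | C=CCOc1ccc(C=O)cc1 | starting material
10 | lithium salt of the carbanion of phosphonate 8 (not isolated) | C=CCOc1ccc(Br)cc1[C-](c1cc(O[Si](C)(C)C(C)(C)C)cc(O[Si](C)(C)C(C)(C)C)c1)P(=O)(OCC)OCC.[Li+] | intermediate
11 | 1-(allyloxy)-2-{2-[4-(allyloxy)phenyl]-1-{3,5-bis[(tert-butyldimethylsilyl)oxy]phenyl}ethenyl}-4-bromobenzene (E/Z mixture, alkene geometry not specified) | C=CCOc1ccc(C=C(c2cc(Br)ccc2OCC=C)c2cc(O[Si](C)(C)C(C)(C)C)cc(O[Si](C)(C)C(C)(C)C)c2)cc1 | intermediate
12 | 4-bromo-2-[1-{3,5-bis[(tert-butyldimethylsilyl)oxy]phenyl}-2-(4-hydroxyphenyl)ethenyl]phenol (E/Z mixture, alkene geometry not specified) | Oc1ccc(C=C(c2cc(Br)ccc2O)c2cc(O[Si](C)(C)C(C)(C)C)cc(O[Si](C)(C)C(C)(C)C)c2)cc1 | intermediate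
13 | 4-[2-(5-bromo-2-hydroxyphenyl)-2-{3,5-bis[(tert-butyldimethylsilyl)oxy]phenyl}ethylidene]cyclohexa-2,5-dien-1-one (not isolated; shown as the enantiomer that closes to 14, in equilibrium with its mirror image through 12) | O=C1C=CC(=C[C@H](c2cc(Br)ccc2O)c2cc(O[Si](C)(C)C(C)(C)C)cc(O[Si](C)(C)C(C)(C)C)c2)C=C1 | intermediate
14 | 4-[(2S,3S)-3-{3,5-bis[(tert-butyldimethylsilyl)oxy]phenyl}-5-bromo-2,3-dihydro-1-benzofuran-2-yl]phenol | Oc1ccc([C@H]2Oc3ccc(Br)cc3[C@@H]2c2cc(O[Si](C)(C)C(C)(C)C)cc(O[Si](C)(C)C(C)(C)C)c2)cc1 | intermediate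
15 | (2S,3S)-3-{3,5-bis[(tert-butyldimethylsilyl)oxy]phenyl}-5-bromo-2-{4-[(tert-butyldimethylsilyl)oxy]phenyl}-2,3-dihydro-1-benzofuran | CC(C)(C)[Si](C)(C)Oc1ccc([C@H]2Oc3ccc(Br)cc3[C@@H]2c2cc(O[Si](C)(C)C(C)(C)C)cc(O[Si](C)(C)C(C)(C)C)c2)cc1 | intermediate
16 | (2S,3S)-3-{3,5-bis[(tert-butyldimethylsilyl)oxy]phenyl}-5-[(E)-2-{3,5-bis[(tert-butyldimethylsilyl)oxy]phenyl}ethenyl]-2-{4-[(tert-butyldimethylsilyl)oxy]phenyl}-2,3-dihydro-1-benzofuran | CC(C)(C)[Si](C)(C)Oc1ccc([C@H]2Oc3ccc(/C=C/c4cc(O[Si](C)(C)C(C)(C)C)cc(O[Si](C)(C)C(C)(C)C)c4)cc3[C@@H]2c2cc(O[Si](C)(C)C(C)(C)C)cc(O[Si](C)(C)C(C)(C)C)c2)cc1 | intermediate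
17 | (2S,3S)-trans-δ-viniferin | Oc1ccc([C@H]2Oc3ccc(/C=C/c4cc(O)cc(O)c4)cc3[C@@H]2c2cc(O)cc(O)c2)cc1 | target

Total step count: 11
Longest linear sequence: 9 steps (1 → 2 → 7 → 8 → 11 → 12 → 14 → 15 → 16 → 17, i.e. steps 1, 4, 5, 6, 7, 8, 9, 10, 11)

Steps most likely to fail

1. Step 8 (new method). The acid may be too weak to protonate the trisubstituted alkene at a useful rate. The two enantiomeric quinone methides may close at similar rates, giving low enantiomeric excess. The quinone methide may be trapped between molecules, or the product may reopen and lose configuration at C3. A stronger chiral acid would be only a change of conditions. The fallback uses known chemistry and sets out from 12. An achiral Brønsted acid (diphenyl hydrogen phosphate, 10 mol%, toluene, rt) should effect the same cycloisomerisation without induction and give the racemic trans compound, that is 14 together with its mirror image 4-[(2R,3R)-3-{3,5-bis[(tert-butyldimethylsilyl)oxy]phenyl}-5-bromo-2,3-dihydro-1-benzofuran-2-yl]phenol F1. Preparative chromatography on a chiral stationary phase (amylose tris(3,5-dimethylphenylcarbamate), supercritical CO2/MeOH) separates the two, and the (2S,3S) component re-enters the route as 14.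

2. Step 6. The hindered, doubly aryl-stabilised carbanion may add to the aldehyde too slowly, or the adduct may revert, so that 8 is recovered. The fallback sets out from 7 (it also bypasses step 5) and comes back at 11.
- Oxidation of 7 with MnO2 (CH2Cl2, rt) should give [2-(allyloxy)-5-bromophenyl]{3,5-bis[(tert-butyldimethylsilyl)oxy]phenyl}methanone F2.
- Aldehyde 9 is reduced with NaBH4 (MeOH, 0 °C) to 4-(allyloxy)benzyl alcohol F3, which SOCl2 (CH2Cl2, 0 °C) converts into 4-(allyloxy)benzyl chloride F4 and Mg (THF, 0 °C) into 4-(allyloxy)benzylmagnesium chloride F5.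
- Addition of F5 to F2 (THF, 0 °C; aq. NH4Cl) gives 1-[2-(allyloxy)-5-bromophenyl]-2-[4-(allyloxy)phenyl]-1-{3,5-bis[(tert-butyldimethylsilyl)oxy]phenyl}ethanol F6.
- Catalytic TsOH·H2O in toluene at 60 °C dehydrates F6 to 11. Because the ring A oxygen is still allylated, this acid cannot close the dihydrofuran ring.

3. Step 10. Oxidative addition into the electron-rich C–Br bond may be slow, styrene 3 may polymerise, and some 1,1-diarylethylene regioisomer may form. The fallback sets out from 15 and comes back at 16. Stille coupling of 15 with tributyl(vinyl)stannane (Pd(PPh3)4, toluene, 100 °C) should give (2S,3S)-3-{3,5-bis[(tert-butyldimethylsilyl)oxy]phenyl}-2-{4-[(tert-butyldimethylsilyl)oxy]phenyl}-5-ethenyl-2,3-dihydro-1-benzofuran F7. Cross-metathesis of F7 with an excess of 3 (second-generation Grubbs catalyst (H2IMes)(PCy3)Cl2Ru=CHPh, CH2Cl2, 40 °C) then gives the E-stilbene 16.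

Further compounds
F1 | step 8 | 4-[(2R,3R)-3-{3,5-bis[(tert-butyldimethylsilyl)oxy]phenyl}-5-bromo-2,3-dihydro-1-benzofuran-2-yl]phenol | Oc1ccc([C@@H]2Oc3ccc(Br)cc3[C@H]2c2cc(O[Si](C)(C)C(C)(C)C)cc(O[Si](C)(C)C(C)(C)C)c2)cc1
F2 | step 6 | [2-(allyloxy)-5-bromophenyl]{3,5-bis[(tert-butyldimethylsilyl)oxy]phenyl}methanone | C=CCOc1ccc(Br)cc1C(=O)c1cc(O[Si](C)(C)C(C)(C)C)cc(O[Si](C)(C)C(C)(C)C)c1
F3 | step 6 | 4-(allyloxy)benzyl alcohol | OCc1ccc(OCC=C)cc1
F4 | step 6 | 4-(allyloxy)benzyl chloride | ClCc1ccc(OCC=C)cc1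
F5 | step 6 | 4-(allyloxy)benzylmagnesium chloride | Cl[Mg]Cc1ccc(OCC=C)cc1
F6 | step 6 | 1-[2-(allyloxy)-5-bromophenyl]-2-[4-(allyloxy)phenyl]-1-{3,5-bis[(tert-butyldimethylsilyl)oxy]phenyl}ethanol (racemic) | C=CCOc1ccc(CC(O)(c2cc(Br)ccc2OCC=C)c2cc(O[Si](C)(C)C(C)(C)C)cc(O[Si](C)(C)C(C)(C)C)c2)cc1
F7 | step 10 | (2S,3S)-3-{3,5-bis[(tert-butyldimethylsilyl)oxy]phenyl}-2-{4-[(tert-butyldimethylsilyl)oxy]phenyl}-5-ethenyl-2,3-dihydro-1-benzofuran | CC(C)(C)[Si](C)(C)Oc1ccc([C@H]2Oc3ccc(C=C)cc3[C@@H]2c2cc(O[Si](C)(C)C(C)(C)C)cc(O[Si](C)(C)C(C)(C)C)c2)cc1
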